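**Plan**
1. Retrosynthetic cuts, in order: the C8–O angelate ester; C4=C5 (ring-closing metathesis); then C2–C3 and C1–C10 of the furanone together, as a [3+2] cycloaddition of a C3–O–C10 carbonyl ylide with a two-carbon ynol ether, N2 being the extruded placeholder; then the temporary oxadiazoline (C10–N, C10–O, C3–O8); C8–C9 (acetone aldol); C11–CH3 and C7–C8 (enolate methylation, vinyl conjugate addition).
2. Forward order of rings: γ-lactone (bought, chiral pool), then a temporary bridged 1,3-dioxane/oxadiazoline, then the furanone (N=N exchanged for C1=C2, tether cut by acid), and the ten-membered carbocycle last.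
3. Enabling feature: in the five-membered furanone ring the ring oxygen is flanked by C3 and C10. C3–O–C10 is therefore a masked carbonyl ylide, and C2–C1(=O) is a ketene-level two-carbon unit. The C8 oxygen sits 1,3 to C10 and can be tied to C3, which puts the ylide inside a six-membered ring.
4. Helpers and their removal: the N=N bridge leaves as N2 (step 10); the O8–C3 tether and the ethyl group of the ynol ether are removed in step 11; TBDPS is removed in step 13.
5. Stereochemistry: C6 comes from (S)-5-(hydroxymethyl)butenolide. C7 and C11 are set by anti addition and anti alkylation on the lactone. C8 is set by L-proline control. C10 is relayed from C8 through the cyclic ylide. The angelate Z geometry comes from angelic acid, and C4=C5 Z from ring constraint.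

Key step: step 10

Assumption: germacrane numbering of the target is used for all intermediates (C1 ketone, C2=C3, C4=C5, C6–O lactone, C8–O ester, C10 quaternary, O8 = oxygen on C8). The acylhydrazone is handled as a C=N E/Z mixture, since the oxidation consumes both isomers.

**Step 1**
Reactants: 1 (S)-5-(hydroxymethyl)furan-2(5H)-one
Product: 2 (S)-5-[(tert-butyldiphenylsilyloxy)methyl]furan-2(5H)-one
Conditions: TBDPSCl, imidazole, CH2Cl2, 0 °C to rt
Reagents that add atoms: tert-butyldiphenylsilyl chloride, CC(C)(C)[Si](Cl)(c1ccccc1)c1ccccc1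
Why: Standard silyl ether protection of a primary alcohol; C6 is taken unchanged from the chiral pool, and the bulky group later shields one face of the butenolide.

**Step 2**
Reactants: 2 (S)-5-[(tert-butyldiphenylsilyloxy)methyl]furan-2(5H)-one
Product: 3 (4R,5S)-5-[(tert-butyldiphenylsilyloxy)methyl]-4-vinyldihydrofuran-2(3H)-one (vinyl trans to the CH2OSi group)
Conditions: CH2=CHMgBr, CuBr·SMe2 (10 mol %), THF, −78 to −40 °C; aq NH4Cl
Reagents that add atoms: vinylmagnesium bromide, C=C[Mg]Br
Why: Copper-catalysed conjugate addition of a Grignard reagent to a butenolide; the nucleophile should add anti to the C6 substituent and so set C7 trans to C6.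

**Step 3**
Reactants: 3 (4R,5S)-5-[(tert-butyldiphenylsilyloxy)methyl]-4-vinyldihydrofuran-2(3H)-one
Product: 4 (3S,4S,5S)-5-[(tert-butyldiphenylsilyloxy)methyl]-3-methyl-4-vinyldihydrofuran-2(3H)-one (all-trans)
Conditions: LDA, THF, −78 °C; MeI
Reagents that add atoms: iodomethane, CI
Why: Lactone enolate alkylation; MeI should approach anti to the neighbouring C7 vinyl group and set C11 trans to C7, which is also the thermodynamically preferred arrangement.

**Step 4**
Reactants: 4 (3S,4S,5S)-5-[(tert-butyldiphenylsilyloxy)methyl]-3-methyl-4-vinyldihydrofuran-2(3H)-one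
Product: 5 (2S,3S,4S)-2-[(tert-butyldiphenylsilyloxy)methyl]-4-methyl-5-oxotetrahydrofuran-3-carbaldehyde
Conditions: O3, CH2Cl2, −78 °C; Me2S
Reagents that add atoms: ozone, [O-][O+]=O
Why: Ozonolysis with reductive work-up cleaves the only C=C bond to the C8 aldehyde under neutral conditions that should spare the epimerisable, β-acyloxy-substituted C7 centre.

**Step 5**
Reactants: 5 (2S,3S,4S)-2-[(tert-butyldiphenylsilyloxy)methyl]-4-methyl-5-oxotetrahydrofuran-3-carbaldehyde
Product: 6 (3S,4R,5S)-5-[(tert-butyldiphenylsilyloxy)methyl]-4-[(1R)-1-hydroxy-3-oxobutyl]-3-methyldihydrofuran-2(3H)-one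
Conditions: acetone–DMSO (1:4), L-proline (30 mol %), rt
Reagents that add atoms: acetone, CC(C)=O
Why: Proline-catalysed direct intermolecular aldol reaction (enamine catalysis) with an α-branched aldehyde, the best acceptor class; catalyst control by L-proline should deliver the 8R carbinol.

**Step 6**
Reactants: 7 methacryloyl chloride; 8 tert-butyl carbazate
Product: 9 tert-butyl 2-methacryloylhydrazine-1-carboxylate
Conditions: Et3N, CH2Cl2, 0 °C
Reagents that add atoms: none
Why: Schotten–Baumann-type N-acylation of the free NH2 group of the carbazate; no stereocentre is involved.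

**Step 7**
Reactants: 9 tert-butyl 2-methacryloylhydrazine-1-carboxylate
Product: 10 methacrylohydrazide trifluoroacetate salt
Conditions: TFA, CH2Cl2, 0 °C to rt
Reagents that add atoms: trifluoroacetic acid, OC(=O)C(F)(F)F
Why: Acidolytic Boc cleavage; keeping the hydrazide as its salt should suppress aza-Michael self-addition and polymerisation.

**Step 8**
Reactants: 6 β-hydroxy ketone; 10 methacrylohydrazide trifluoroacetate salt
Product: 11 methacryloyl hydrazone of 6 (C10=N–NH–C3(=O)–C4(CH3)=CH2, E/Z mixture at C=N; C6, C7, C8, C11 as in 6)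
Conditions: NaOAc, EtOH, rt
Reagents that add atoms: none
Why: Acylhydrazone condensation under acetate buffer, chemoselective for the ketone over the lactone; no stereocentre is touched.

**Step 9**
Reactants: 11 methacryloyl hydrazone of 6
Product: 12 (1R,3R,5R)-1-isopropenyl-5-methyl-2,8-dioxa-6,7-diazabicyclo[3.2.1]oct-6-ene carrying the lactone unit of 6 equatorially at C3 (bicycle C1 = C3, C3 = C8, C5 = C10 of the target)
Conditions: PhI(OAc)2, CH2Cl2, 0 °C to rt
Reagents that add atoms: none
Why: Hypervalent-iodine oxidative cyclisation of a ketone N-acylhydrazone to a 2-alkoxy-Δ3-1,3,4-oxadiazoline: the amide oxygen closes onto C10 and the resulting oxadiazolium ion is captured by an alcohol, here the C8 hydroxyl through a six-membered ring; the bridge forces C3 and C10 cis, and both centres are erased again in step 10.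

**Step 10**
Reactants: 12 bridged oxadiazoline; 13 ethoxyacetylene
Product: 15 (1S,3R,5R)-6-ethoxy-1-isopropenyl-5-methyl-2,8-dioxabicyclo[3.2.1]oct-6-ene carrying the lactone unit of 6 equatorially at C3, via carbonyl ylide 14 (not isolated)
Conditions: 13 (10 equiv), PhMe, sealed tube, 90 °C
Reagents that add atoms: none
Why: Proposed new method: on heating, 12 should lose N2 by retro-1,3-dipolar cleavage of its two C–N bonds and leave the six-membered cyclic carbonyl ylide 14 (C10–O–C3, carbanion-like at the dialkyl terminus C10, dioxocarbenium-like at C3), which ethoxyacetylene intercepts in a concerted, asynchronous, suprafacial [3+2] cycloaddition that forms C2–C3 and C1–C10 in one event, so that the N=N bridge is exchanged for the C1=C2 unit of the furanone. The closest known reaction types are the thermolysis of monocyclic 2-alkoxy-Δ3-1,3,4-oxadiazolines to carbonyl ylides that are trapped by dipolarophiles, and the alkyne cycloadditions of six-membered ester-derived carbonyl ylides that give 2,8-dioxabicyclo[3.2.1]octenes; the bridged azo precursor, the unstabilised C10 terminus and the ynol ether partner are new. The one ring closed is the five-membered ring O–C3–C2–C1–C10, by intermolecular 4π+2π addition across the two termini of the dipole. C10 is the lasting new stereocentre and is controlled by C8: addition to the ylide face that lets the 1,3-dioxane ring develop as a chair with the lactone substituent on C8 equatorial (exo, syn to the oxygen bridge) gives the 8R,10R relation, whereas the other face needs a boat or an axial substituent; C3 is fixed by the bridge and is erased in step 11. The regioselectivity needed is polarity-matched, since the nucleophilic terminal carbon of the ynol ether bonds to the electrophilic C3 and the ethoxy-bearing carbon to the nucleophilic C10. The O8–C3 tether holds the isopropenyl and methyl groups on the outer positions of the dipole, which blocks 1,5-electrocyclisation onto the isopropenyl group, leaves no hydrogen on C4 for a carbene 1,2-shift and keeps any ylide-to-carbene/ketone fragmentation intramolecular and reversible, while the excess of 13 favours trapping.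

**Step 11**
Reactants: 15 ethoxy-dioxabicyclooctene cycloadduct
Product: 16 (2R)-2-[(2R)-2-hydroxy-2-(lactone unit of 6)ethyl]-2-methyl-5-isopropenylfuran-3(2H)-one (free C8–OH, 10R)
Conditions: 0.5 M HCl, THF–H2O, 0 °C to rt
Reagents that add atoms: water, O
Why: Acid hydrolysis of a vinylogous orthoester (enol ether/ketal hydrolysis with β-alkoxy loss): ionisation at C3 releases O8 as the C8 hydroxyl, water adds at C1 of the ethoxy-stabilised cation and ethanol leaves, giving the conjugated 3(2H)-furanone without touching C10.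

**Step 12**
Reactants: 16 hydroxy furanone; 17 angelic acid
Product: 18 8-O-angelate of 16 (8R, Z ester)
Conditions: 17, 2,4,6-Cl3C6H2COCl, Et3N, PhMe, rt; then 16, 80 °C
Reagents that add atoms: none
Why: Yamaguchi-type mixed-anhydride esterification run without DMAP, the protocol of choice for angelates because it avoids Z-to-E isomerisation; C8 is retained, and any ring-closed ketal tautomer of 16 should be drained through reversible β-alkoxy elimination.

**Step 13**
Reactants: 18 angelate silyl ether
Product: 19 primary alcohol (C5–OH; all stereocentres unchanged)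
Conditions: HF·pyridine, THF, 0 °C to rt
Reagents that add atoms: none
Why: Fluoride-mediated desilylation under mildly acidic conditions that should spare both esters and the base-sensitive furanone.

**Step 14**
Reactants: 19 primary alcohol
Product: 20 C5 aldehyde
Conditions: Dess–Martin periodinane, CH2Cl2, rt
Reagents that add atoms: none
Why: Dess–Martin oxidation of the only free alcohol under near-neutral conditions, chosen to limit epimerisation at C6.

**Step 15**
Reactants: 20 C5 aldehyde
Product: 21 seco-diene (C6 vinyl, C3 isopropenyl)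
Conditions: Ph3PCH3Br, KOtBu, THF, 0 °C; then 20, −78 to 0 °C
Reagents that add atoms: methyltriphenylphosphonium bromide, C[P+](c1ccccc1)(c1ccccc1)c1ccccc1.[Br-]
Why: Wittig methylenation; the aldehyde should react far faster than the hindered vinylogous-ester ketone C1 and the two esters, and the low temperature limits loss of configuration at C6.

**Step 16**
Reactants: 21 seco-diene
Product: 22 target, CNP0278264.1 (6R,7R,8R,10R,11S; 4Z; angelate Z)
Conditions: second-generation Hoveyda–Grubbs catalyst (15 mol %), PhMe (1 mM), 90 °C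
Reagents that add atoms: none
Why: Ring-closing metathesis; the catalyst should load on the monosubstituted C5 vinyl group and close onto the isopropenyl group with loss of ethene, and the oxygen-bridged medium ring should accept only the cis (Z) trisubstituted C4=C5 bond.

**Compound list**
1 | (S)-5-(hydroxymethyl)furan-2(5H)-one | OC[C@H]1OC(=O)C=C1 | starting material
2 | (S)-5-[(tert-butyldiphenylsilyloxy)methyl]furan-2(5H)-one | CC(C)(C)[Si](c1ccccc1)(c1ccccc1)OC[C@H]1OC(=O)C=C1 | intermediate
3 | (4R,5S)-4-vinyl lactone | CC(C)(C)[Si](c1ccccc1)(c1ccccc1)OC[C@H]1OC(=O)C[C@@H]1C=C | intermediate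
4 | (3S,4S,5S)-3-methyl-4-vinyl lactone (all-trans) | CC(C)(C)[Si](c1ccccc1)(c1ccccc1)OC[C@H]1OC(=O)[C@@H](C)[C@@H]1C=C | intermediate
5 | (2S,3S,4S)-lactone carbaldehyde (C8 aldehyde) | CC(C)(C)[Si](c1ccccc1)(c1ccccc1)OC[C@H]1OC(=O)[C@@H](C)[C@@H]1C=O | intermediate
6 | (8R)-β-hydroxy methyl ketone | CC(C)(C)[Si](c1ccccc1)(c1ccccc1)OC[C@H]1OC(=O)[C@@H](C)[C@@H]1[C@H](O)CC(C)=O | intermediate
7 | methacryloyl chloride | C=C(C)C(=O)Cl | starting material
8 | tert-butyl carbazate | CC(C)(C)OC(=O)NN | starting material
9 | tert-butyl 2-methacryloylhydrazine-1-carboxylate | C=C(C)C(=O)NNC(=O)OC(C)(C)C | intermediate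
10 | methacrylohydrazide trifluoroacetate salt | C=C(C)C(=O)NN.OC(=O)C(F)(F)F | intermediate
11 | methacryloyl hydrazone of 6 (E/Z at C=N) | CC(C)(C)[Si](c1ccccc1)(c1ccccc1)OC[C@H]1OC(=O)[C@@H](C)[C@@H]1[C@H](O)CC(C)=NNC(=O)C(C)=C | intermediate
12 | bridged 2,8-dioxa-6,7-diazabicyclo[3.2.1]oct-6-ene | CC(C)(C)[Si](c1ccccc1)(c1ccccc1)OC[C@H]1OC(=O)[C@@H](C)[C@@H]1[C@H]2C[C@@]3(C)O[C@@](O2)(N=N3)C(C)=C | intermediate
13 | ethoxyacetylene | C#COCC | starting material
14 | six-membered cyclic carbonyl ylide (not isolated) | CC(C)(C)[Si](c1ccccc1)(c1ccccc1)OC[C@H]1OC(=O)[C@@H](C)[C@@H]1[C@H]2C[C-](C)[O+]=C(O2)C(C)=C | intermediate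
15 | 6-ethoxy-2,8-dioxabicyclo[3.2.1]oct-6-ene cycloadduct | CC(C)(C)[Si](c1ccccc1)(c1ccccc1)OC[C@H]1OC(=O)[C@@H](C)[C@@H]1[C@H]2C[C@@]3(C)O[C@@](O2)(C=C3OCC)C(C)=C | intermediate
16 | (8R,10R)-hydroxy 5-isopropenyl-3(2H)-furanone | CC(C)(C)[Si](c1ccccc1)(c1ccccc1)OC[C@H]1OC(=O)[C@@H](C)[C@@H]1[C@H](O)C[C@@]2(C)OC(=CC2=O)C(C)=C | intermediate
17 | angelic acid, (Z)-2-methylbut-2-enoic acid | C/C=C(/C)C(=O)O | starting material
18 | 8-O-angelate silyl ether | CC(C)(C)[Si](c1ccccc1)(c1ccccc1)OC[C@H]1OC(=O)[C@@H](C)[C@@H]1[C@H](OC(=O)/C(C)=C\C)C[C@@]2(C)OC(=CC2=O)C(C)=C | intermediate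
19 | C5 primary alcohol | OC[C@H]1OC(=O)[C@@H](C)[C@@H]1[C@H](OC(=O)/C(C)=C\C)C[C@@]2(C)OC(=CC2=O)C(C)=C | intermediate
20 | C5 aldehyde | O=C[C@H]1OC(=O)[C@@H](C)[C@@H]1[C@H](OC(=O)/C(C)=C\C)C[C@@]2(C)OC(=CC2=O)C(C)=C | intermediate
21 | seco-diene | C=C[C@H]1OC(=O)[C@@H](C)[C@@H]1[C@H](OC(=O)/C(C)=C\C)C[C@@]2(C)OC(=CC2=O)C(C)=C | intermediate
22 | CNP0278264.1 | C/C=C(/C)C(=O)O[C@@H]1C[C@@]2(C)OC(=CC2=O)/C(C)=C\[C@H]2OC(=O)[C@@H](C)[C@@H]21 | target

**Totals**
Total step count: 16.
Longest linear sequence: 14 steps (steps 1–5 and 8–16).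

**Steps most likely to fail**

1. **Step 10.**
   - What may go wrong: the ylide may collapse faster than it is trapped. The possible routes are fragmentation to an alkoxy(vinyl)carbene and the ketone, hydrogen shift, or cycloreversion of 12 to a diazoalkane and a methacrylate. It may also be trapped with poor facial selectivity at C10.
   - Fallback (known chemistry, from 6 back to 16): the C8 hydroxyl of 6 is silylated (TESCl, imidazole) to the triethylsilyl ether F1.
   - 4-Methylpent-4-en-1-yn-3-ol F2 (ethynylmagnesium bromide plus methacrolein) is doubly lithiated (n-BuLi, THF, −78 °C) and added to the ketone of F1 to give the propargylic diol F3. The C10 epimers are separated by chromatography; the C3 carbinol epimers are carried on together.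
   - MnO2 in CH2Cl2 oxidises only the allylic–propargylic C3 carbinol to the ynone F4.
   - Conjugate addition of Et2NH at C1 gives the enaminone F5. Aqueous AcOH hydrolyses it to the 1,3-diketone, which cyclodehydrates through the C10 hydroxyl and loses the TES group to give 16.

2. **Step 9.**
   - What may go wrong: the oxadiazolium ion may be captured by acetate instead of the C8 hydroxyl, or the oxidation may stop at an open azo acetate.
   - Fallback (from 11 back to 12): the oxidation is run in methanol (PhI(OAc)2, MeOH, 0 °C). This is the best-documented intermolecular variant and gives the monocyclic 2-methoxy oxadiazoline F6.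
   - A separate acid-catalysed alkoxy exchange (cat. TFA, benzene, 4 Å molecular sieves) then replaces the methoxy group by the internal C8 hydroxyl and closes the bridge.

3. **Step 16.**
   - What may go wrong: oligomerisation, or no closure at all, because of the strain of the bridged medium ring and the low reactivity of the conjugated 1,1-disubstituted alkene.
   - Fallback (from 6 back to 22): ketone 6 is condensed with commercial propanohydrazide to the propanoyl hydrazone F7. This is taken through the conditions of steps 9–14: bridged oxadiazoline F8, carbonyl ylide F9, cycloadduct F10, 5-ethylfuranone alcohol F11, angelate F12, primary alcohol F13 and aldehyde F14.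
   - Deprotonation of the 5-ethyl group at C4 (LiHMDS, THF, −78 °C, high dilution) gives the extended furanone enolate, which closes the ring by intramolecular vinylogous aldol addition to the C5 aldehyde (macrocyclic aldol F15).
   - Mesylation (MsCl, Et3N) to the mesylate F16, followed by DBU-induced vinylogous E1cB elimination, installs the conjugated C4=C5 bond and gives 22.

**Further compounds**
F1 | step 10 | C8 triethylsilyl ether of 6 | CC(C)(C)[Si](c1ccccc1)(c1ccccc1)OC[C@H]1OC(=O)[C@@H](C)[C@@H]1[C@H](O[Si](CC)(CC)CC)CC(C)=O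
F2 | step 10 | 4-methylpent-4-en-1-yn-3-ol (racemic) | C#CC(O)C(C)=C
F3 | step 10 | propargylic diol (10R; C3 carbinol epimers) | CC(C)(C)[Si](c1ccccc1)(c1ccccc1)OC[C@H]1OC(=O)[C@@H](C)[C@@H]1[C@H](O[Si](CC)(CC)CC)C[C@@](C)(O)C#CC(O)C(C)=C
F4 | step 10 | γ-hydroxy ynone | CC(C)(C)[Si](c1ccccc1)(c1ccccc1)OC[C@H]1OC(=O)[C@@H](C)[C@@H]1[C@H](O[Si](CC)(CC)CC)C[C@@](C)(O)C#CC(=O)C(C)=C
F5 | step 10 | diethylamino enaminone | CC(C)(C)[Si](c1ccccc1)(c1ccccc1)OC[C@H]1OC(=O)[C@@H](C)[C@@H]1[C@H](O[Si](CC)(CC)CC)C[C@@](C)(O)C(=CC(=O)C(C)=C)N(CC)CC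
F6 | step 9 | monocyclic 2-methoxy-2-isopropenyl-5-methyl-Δ3-1,3,4-oxadiazoline with free C8–OH (mixture at C3 and C10) | CC(C)(C)[Si](c1ccccc1)(c1ccccc1)OC[C@H]1OC(=O)[C@@H](C)[C@@H]1[C@H](O)CC2(C)OC(OC)(N=N2)C(C)=C
F7 | step 16 | propanoyl hydrazone of 6 (E/Z at C=N) | CC(C)(C)[Si](c1ccccc1)(c1ccccc1)OC[C@H]1OC(=O)[C@@H](C)[C@@H]1[C@H](O)CC(C)=NNC(=O)CC
F8 | step 16 | 1-ethyl bridged oxadiazoline | CC(C)(C)[Si](c1ccccc1)(c1ccccc1)OC[C@H]1OC(=O)[C@@H](C)[C@@H]1[C@H]2C[C@@]3(C)O[C@@](O2)(N=N3)CC
F9 | step 16 | ethyl-substituted cyclic carbonyl ylide (not isolated) | CC(C)(C)[Si](c1ccccc1)(c1ccccc1)OC[C@H]1OC(=O)[C@@H](C)[C@@H]1[C@H]2C[C-](C)[O+]=C(O2)CC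
F10 | step 16 | 1-ethyl-6-ethoxy-2,8-dioxabicyclo[3.2.1]oct-6-ene cycloadduct | CC(C)(C)[Si](c1ccccc1)(c1ccccc1)OC[C@H]1OC(=O)[C@@H](C)[C@@H]1[C@H]2C[C@@]3(C)O[C@@](O2)(C=C3OCC)CC
F11 | step 16 | (8R,10R)-hydroxy 5-ethyl-3(2H)-furanone | CC(C)(C)[Si](c1ccccc1)(c1ccccc1)OC[C@H]1OC(=O)[C@@H](C)[C@@H]1[C@H](O)C[C@@]2(C)OC(=CC2=O)CC
F12 | step 16 | 8-O-angelate of F11 | CC(C)(C)[Si](c1ccccc1)(c1ccccc1)OC[C@H]1OC(=O)[C@@H](C)[C@@H]1[C@H](OC(=O)/C(C)=C\C)C[C@@]2(C)OC(=CC2=O)CC
F13 | step 16 | C5 primary alcohol, 5-ethyl series | OC[C@H]1OC(=O)[C@@H](C)[C@@H]1[C@H](OC(=O)/C(C)=C\C)C[C@@]2(C)OC(=CC2=O)CC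
F14 | step 16 | C5 aldehyde, 5-ethyl series | O=C[C@H]1OC(=O)[C@@H](C)[C@@H]1[C@H](OC(=O)/C(C)=C\C)C[C@@]2(C)OC(=CC2=O)CC
F15 | step 16 | macrocyclic vinylogous aldol (epimers at C4 and C5) | C/C=C(/C)C(=O)O[C@@H]1C[C@@]2(C)OC(=CC2=O)C(C)C(O)[C@H]2OC(=O)[C@@H](C)[C@@H]21
F16 | step 16 | C5 mesylate of F15 | C/C=C(/C)C(=O)O[C@@H]1C[C@@]2(C)OC(=CC2=O)C(C)C(OS(C)(=O)=O)[C@H]2OC(=O)[C@@H](C)[C@@H]21
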